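**Retrosynthetic overview**
1. The oxirane is closed last, from the tertiary alcohol on the spiro carbon onto a CH2–sulfonate. This C(OH)–CH2OH pair is the reduced form of a C(OH)–CO2Me pair.
2. Enabling feature: the spiro carbon of the cyclopentenone ring carries one oxygen and one exocyclic carbon (the oxirane CH2). It lies between the aryl-bearing alkene carbon and the C(OMe)(aryl) carbon, which is the retron of a benzilic ester rearrangement. Counting the oxirane CH2 carbon back into the ring gives a six-membered ring with para aryl groups and four oxygenated carbons, i.e. a 2,5-diaryl-3,6-dioxygenated 1,4-benzoquinone.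
3. Key disconnection: cyclopentenone hydroxy ester ⇒ flat, achiral 2-hydroxy-5-methoxy-3,6-diarylbenzoquinone + 2 MeOH. The enol carbon is methoxylated oxidatively, then a 1,2-shift contracts the six-membered ring to five, so both stereocentres arise in one operation.
4. The quinone comes from bromanil by twofold methoxide substitution, twofold Suzuki–Miyaura coupling and saponification of one vinylogous ester.
5. Ring order: the aryl rings and the six-membered ring are bought, the six-membered ring is contracted to the cyclopentenone ring (step 4), and the oxirane ring is closed in step 9.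

Key step: step 4

Assumption: the iodane of step 4 is made beforehand from the commercial iodoarene with AcOOH/AcOH (not counted as a step) and is defined as the antipode that leads to the required series; its sense of induction on this substrate class must be checked in a test run.

**Step 1**
Reactants: 1 tetrabromo-1,4-benzoquinone (bromanil)
Product: 2 2,5-dibromo-3,6-dimethoxy-1,4-benzoquinone
Conditions: NaOMe (2.05 equiv), MeOH, 0 °C to rt
Reagents that add atoms: sodium methoxide, C[O-].[Na+]
Why: Twofold addition–elimination (vinylogous acyl substitution) on the haloquinone; the first methoxy group deactivates, as a vinylogous ester, the carbonyl that would accept attack at the other positions, so the second methoxide should enter para to the first.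

**Step 2**
Reactants: 2 2,5-dibromo-3,6-dimethoxy-1,4-benzoquinone; 3 4-(benzyloxy)phenylboronic acid (2.4 equiv)
Product: 4 2,5-dimethoxy-3,6-bis[4-(benzyloxy)phenyl]-1,4-benzoquinone
Conditions: PdCl2(dppf) (5 mol %), K2CO3, dioxane/H2O, 80 °C
Reagents that add atoms: none
Why: Twofold Suzuki–Miyaura coupling; the C–Br bonds of the bromoquinone are vinylogous acyl bromides that should add readily to zerovalent palladium, and the enol and benzyl ethers are inert to the mild base.

**Step 3**
Reactants: 4 2,5-dimethoxy-3,6-bis[4-(benzyloxy)phenyl]-1,4-benzoquinone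
Product: 5 2-hydroxy-5-methoxy-3,6-bis[4-(benzyloxy)phenyl]-1,4-benzoquinone
Conditions: NaOH (1.1 equiv), THF/H2O, rt; then 1 M HCl, 0 °C
Reagents that add atoms: sodium hydroxide, [Na+].[OH-]
Why: Saponification of one vinylogous ester by addition–elimination; the delocalised anion of 5 forms at once and is a much poorer acceptor than 4, so the second methoxy group should stay.

**Step 4**
Reactants: 5 2-hydroxy-5-methoxy-3,6-bis[4-(benzyloxy)phenyl]-1,4-benzoquinone
Product: 7 methyl (1S,5R)-2,5-bis[4-(benzyloxy)phenyl]-1-hydroxy-3,5-dimethoxy-4-oxocyclopent-2-ene-1-carboxylate, via (3S)-cyclohexenetrione 6 (not isolated)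
Conditions: C2-symmetric 2-(diacetoxy-λ3-iodanyl)-1,3-bis[1-(mesitylcarbamoyl)ethoxy]benzene (1.1 equiv, the enantiomer that gives the (3S)-trione), MeOH (20 equiv), CH2Cl2, −40 °C; then K2CO3 (3 equiv), dry MeOH, −20 to 0 °C
Reagents that add atoms: methanol, CO
Why: Proposed new method: the acidic enol OH of 5 exchanges for acetate on the trivalent iodine centre and methanol attacks the aryl-bearing enol carbon as the iodoarene leaves, giving trione 6 (closest known type: alkoxylative dearomatisation of phenols and naphthols and alpha-oxygenation of 2-substituted 1,3-dicarbonyl enols with aryl-λ3-iodanes, enantioselective with lactamide-armed iodanes mostly for tethered nucleophiles; new is reagent control with external methanol on a hydroxyquinone). Carbonate then lets methanol add to the non-conjugated carbonyl of the 1,2-dione, and in the hemiketal alkoxide the C(OMe)(aryl) carbon shifts to the neighbouring carbonyl carbon, a benzilic ester rearrangement whose closest known case is the ring-contracting first stage of the Hooker oxidation of 3-substituted 2-hydroxyquinones. The cyclopentenone ring is closed by this 1,2-shift, a six-to-five contraction that turns one ring carbon into the exocyclic ester carbon. The C(OMe)(aryl) centre is controlled by the reagent, whose hydrogen-bonded lactamide arms leave one face of the iodine-bound enol open, the two flanking carbonyl groups disfavouring a free cation that would erase this control, and the centre then migrates with retention. The carbinol centre is controlled by the substrate, since the carbon that becomes the ester should swing to the ring face away from the aryl group on the migrating carbon, which puts OH trans to OMe as the target requires. The step needs site selectivity (only one enol carbon is umpoled, only one 1,2-dione is present, and attack on either of its carbonyls followed by shift of the alkyl or the vinyl carbon gives the same skeleton), and the shift must outrun retro-Claisen cleavage, which the alignment of the migrating bond with the adjacent carbonyl group and the low temperature should secure.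

**Step 5**
Reactants: 7 methyl (1S,5R)-2,5-bis[4-(benzyloxy)phenyl]-1-hydroxy-3,5-dimethoxy-4-oxocyclopent-2-ene-1-carboxylate
Product: 8 (1R,2S)-2,5-bis[4-(benzyloxy)phenyl]-1-(hydroxymethyl)-2,4-dimethoxycyclopent-4-ene-1,3-diol (either C3 epimer)
Conditions: LiAlH4 (4 equiv), THF, −10 to 0 °C; aqueous NaOH work-up
Reagents that add atoms: none
Why: Hydride reduction of ester and ketone with LiAlH4; the two quaternary stereocentres are untouched, and the new carbinol carbon may form as either epimer because step 6 makes it planar again.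

**Step 6**
Reactants: 8 (1R,2S)-2,5-bis[4-(benzyloxy)phenyl]-1-(hydroxymethyl)-2,4-dimethoxycyclopent-4-ene-1,3-diol
Product: 9 (4R,5R)-3,5-bis[4-(benzyloxy)phenyl]-4-hydroxy-4-(hydroxymethyl)-2,5-dimethoxycyclopent-2-en-1-one
Conditions: activated MnO2 (excess), CH2Cl2, rt
Reagents that add atoms: none
Why: MnO2 oxidation, selective for the allylic secondary alcohol over the saturated primary and the tertiary alcohol, should restore the enone.

**Step 7**
Reactants: 9 (4R,5R)-3,5-bis[4-(benzyloxy)phenyl]-4-hydroxy-4-(hydroxymethyl)-2,5-dimethoxycyclopent-2-en-1-one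
Product: 10 [(1R,5R)-2,5-bis[4-(benzyloxy)phenyl]-1-hydroxy-3,5-dimethoxy-4-oxocyclopent-2-en-1-yl]methyl (1S,4R)-camphor-10-sulfonate
Conditions: (1S)-(+)-camphor-10-sulfonyl chloride (1.2 equiv), Et3N, DMAP (cat.), CH2Cl2, −10 °C; chromatography or crystallisation
Reagents that add atoms: (1S)-(+)-camphor-10-sulfonyl chloride, CC1(C)[C@@H]2CC[C@]1(C(=O)C2)CS(=O)(=O)Cl
Why: Sulfonylation of the only unhindered (primary) hydroxyl group; because the sulfonyl group is a single enantiomer, any mirror-image material left from step 4 becomes a separable diastereomer, so leaving group and resolving agent are one and the same.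

**Step 8**
Reactants: 10 [(1R,5R)-2,5-bis[4-(benzyloxy)phenyl]-1-hydroxy-3,5-dimethoxy-4-oxocyclopent-2-en-1-yl]methyl (1S,4R)-camphor-10-sulfonate
Product: 11 [(1R,5R)-1-hydroxy-2,5-bis(4-hydroxyphenyl)-3,5-dimethoxy-4-oxocyclopent-2-en-1-yl]methyl (1S,4R)-camphor-10-sulfonate
Conditions: H2 (1 atm), Pd/C (10 wt %), EtOAc, rt
Reagents that add atoms: none
Why: Hydrogenolysis of the two aryl benzyl ethers under neutral conditions, done before the oxirane exists; the tetrasubstituted enone double bond, the hindered tertiary benzylic methyl ether and the sulfonate should react much more slowly.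

**Step 9**
Reactants: 11 [(1R,5R)-1-hydroxy-2,5-bis(4-hydroxyphenyl)-3,5-dimethoxy-4-oxocyclopent-2-en-1-yl]methyl (1S,4R)-camphor-10-sulfonate
Product: 12 (3R,4R)-4,7-bis(4-hydroxyphenyl)-4,6-dimethoxy-1-oxaspiro[2.4]hept-6-en-5-one (target)
Conditions: K2CO3 (4 equiv), MeOH, 0 °C; then pH 7 phosphate buffer
Reagents that add atoms: none
Why: Intramolecular Williamson reaction (3-exo-tet) of the tertiary alkoxide on the neighbouring CH2–sulfonate; no bond to either stereocentre is broken, so both configurations are retained.

**Compound list**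
1 | tetrabromo-1,4-benzoquinone | O=C1C(Br)=C(Br)C(=O)C(Br)=C1Br | starting material
2 | 2,5-dibromo-3,6-dimethoxy-1,4-benzoquinone | COC1=C(Br)C(=O)C(OC)=C(Br)C1=O | intermediate
3 | 4-(benzyloxy)phenylboronic acid | OB(O)c1ccc(OCc2ccccc2)cc1 | starting material
4 | 2,5-dimethoxy-3,6-bis[4-(benzyloxy)phenyl]-1,4-benzoquinone | COC1=C(c2ccc(OCc3ccccc3)cc2)C(=O)C(OC)=C(c2ccc(OCc3ccccc3)cc2)C1=O | intermediate
5 | 2-hydroxy-5-methoxy-3,6-bis[4-(benzyloxy)phenyl]-1,4-benzoquinone | COC1=C(c2ccc(OCc3ccccc3)cc2)C(=O)C(O)=C(c2ccc(OCc3ccccc3)cc2)C1=O | intermediate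
6 | (3S)-3,5-dimethoxy-3,6-bis[4-(benzyloxy)phenyl]cyclohex-5-ene-1,2,4-trione (not isolated) | COC1=C(c2ccc(OCc3ccccc3)cc2)C(=O)C(=O)[C@](OC)(c2ccc(OCc3ccccc3)cc2)C1=O | intermediate
7 | methyl (1S,5R)-2,5-bis[4-(benzyloxy)phenyl]-1-hydroxy-3,5-dimethoxy-4-oxocyclopent-2-ene-1-carboxylate | COC1=C(c2ccc(OCc3ccccc3)cc2)[C@@](O)(C(=O)OC)[C@](OC)(c2ccc(OCc3ccccc3)cc2)C1=O | intermediate
8 | (1R,2S)-2,5-bis[4-(benzyloxy)phenyl]-1-(hydroxymethyl)-2,4-dimethoxycyclopent-4-ene-1,3-diol, C3 undefined | COC1=C(c2ccc(OCc3ccccc3)cc2)[C@@](O)(CO)[C@](OC)(c2ccc(OCc3ccccc3)cc2)C1O | intermediate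
9 | (4R,5R)-3,5-bis[4-(benzyloxy)phenyl]-4-hydroxy-4-(hydroxymethyl)-2,5-dimethoxycyclopent-2-en-1-one | COC1=C(c2ccc(OCc3ccccc3)cc2)[C@@](O)(CO)[C@](OC)(c2ccc(OCc3ccccc3)cc2)C1=O | intermediate
10 | primary (1S,4R)-camphor-10-sulfonate of 9 | COC1=C(c2ccc(OCc3ccccc3)cc2)[C@@](O)(COS(=O)(=O)C[C@]23CC[C@H](CC2=O)C3(C)C)[C@](OC)(c2ccc(OCc3ccccc3)cc2)C1=O | intermediate
11 | bisphenol of 10 | COC1=C(c2ccc(O)cc2)[C@@](O)(COS(=O)(=O)C[C@]23CC[C@H](CC2=O)C3(C)C)[C@](OC)(c2ccc(O)cc2)C1=O | intermediate
12 | (3R,4R)-4,7-bis(4-hydroxyphenyl)-4,6-dimethoxy-1-oxaspiro[2.4]hept-6-en-5-one | COC1=C(c2ccc(O)cc2)[C@@]2(CO2)[C@](OC)(c2ccc(O)cc2)C1=O | target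

Total step count: 9. Longest linear sequence: 9 steps (from 1).

**Steps most likely to fail**

1. Step 4 (Proposed new method).
   - Risk: the iodoarene may leave early through a free cation, with loss of enantiofacial control. The trione may open by retro-Claisen cleavage instead of undergoing the shift. The shift may show poor facial selectivity.
   - Fallback (known chemistry, resolution in place of induction): it sets out from 5. PhI(OAc)2 in MeOH (achiral alkoxylative oxidation of the enol) gives the trione as a racemate, i.e. 6 together with the (3R)-trione F1, which is isolated. K2CO3 in MeOH (benzilic ester rearrangement) then gives 7 together with its mirror image, the (1R,5S)-hydroxy ester F2. The racemate is taken through steps 5 to 7 as written. The mirror-image series runs through the (1S,2R)-triol F3 and the (4S,5S)-diol F4 to the diastereomeric camphorsulfonate F5, which is removed by chromatography or crystallisation. The route is rejoined at 10.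

2. Step 9.
   - Risk: the phenoxide may expel methoxide from the benzylic centre. The tertiary alkoxide may open by retro-aldol cleavage. Methoxide may open the fresh oxirane.
   - Fallback (oxirane before deprotection, so that no phenoxide is present during closure): it sets out from 10. K2CO3 in MeOH closes the ring to the bis(benzyl) ether of the target F6. Catalytic transfer hydrogenolysis (Pd/C, cyclohexa-1,4-diene, EtOAc, short contact) then frees the phenols. The route is rejoined at 12.

3. Step 6.
   - Risk: the hindered allylic alcohol may oxidise sluggishly, or the 1,2-diol may undergo glycol cleavage on MnO2.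
   - Fallback (order reversed, so that no free primary alcohol and no free glycol meets the oxidant): it sets out from 8. The primary hydroxyl group is sulfonylated first with (1S)-(+)-camphor-10-sulfonyl chloride/Et3N to the triol monosulfonate F7. The remaining secondary allylic alcohol is then oxidised with Dess–Martin periodinane. The route is rejoined at 10, where the diastereomer purge is carried out.

**Further compounds**
F1 | step 4 | (3R)-3,5-dimethoxy-3,6-bis[4-(benzyloxy)phenyl]cyclohex-5-ene-1,2,4-trione | COC1=C(c2ccc(OCc3ccccc3)cc2)C(=O)C(=O)[C@@](OC)(c2ccc(OCc3ccccc3)cc2)C1=O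
F2 | step 4 | methyl (1R,5S)-2,5-bis[4-(benzyloxy)phenyl]-1-hydroxy-3,5-dimethoxy-4-oxocyclopent-2-ene-1-carboxylate | COC1=C(c2ccc(OCc3ccccc3)cc2)[C@](O)(C(=O)OC)[C@@](OC)(c2ccc(OCc3ccccc3)cc2)C1=O
F3 | step 4 | (1S,2R)-2,5-bis[4-(benzyloxy)phenyl]-1-(hydroxymethyl)-2,4-dimethoxycyclopent-4-ene-1,3-diol, C3 undefined | COC1=C(c2ccc(OCc3ccccc3)cc2)[C@](O)(CO)[C@@](OC)(c2ccc(OCc3ccccc3)cc2)C1O
F4 | step 4 | (4S,5S)-3,5-bis[4-(benzyloxy)phenyl]-4-hydroxy-4-(hydroxymethyl)-2,5-dimethoxycyclopent-2-en-1-one | COC1=C(c2ccc(OCc3ccccc3)cc2)[C@](O)(CO)[C@@](OC)(c2ccc(OCc3ccccc3)cc2)C1=O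
F5 | step 4 | primary (1S,4R)-camphor-10-sulfonate of F4 | COC1=C(c2ccc(OCc3ccccc3)cc2)[C@](O)(COS(=O)(=O)C[C@]23CC[C@H](CC2=O)C3(C)C)[C@@](OC)(c2ccc(OCc3ccccc3)cc2)C1=O
F6 | step 9 | (3R,4R)-4,7-bis[4-(benzyloxy)phenyl]-4,6-dimethoxy-1-oxaspiro[2.4]hept-6-en-5-one | COC1=C(c2ccc(OCc3ccccc3)cc2)[C@@]2(CO2)[C@](OC)(c2ccc(OCc3ccccc3)cc2)C1=O
F7 | step 6 | primary (1S,4R)-camphor-10-sulfonate of 8, ring carbinol carbon undefined | COC1=C(c2ccc(OCc3ccccc3)cc2)[C@@](O)(COS(=O)(=O)C[C@]23CC[C@H](CC2=O)C3(C)C)[C@](OC)(c2ccc(OCc3ccccc3)cc2)C1O
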